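Take the impurity off first.

| setting | larch | maple | alder | flask |
|---|---|---|---|---|
| starting material | 26 mM | 26 mM | 26 mM | 26 mM |
| acid | 0.13 mM | 0.52 mM | 0.26 mM | 0.260 mM |
| protic impurity | 5.2 mM | 5.2 mM | 10 mM | 5.20 mM |
| remark | run made earlier | run made earlier | run made earlier |  |
| time |  |  |  | 30 h |

- larch (time / h: starting material / %, product / %): 1.50: 93, 2; 5.00: 81, 2; 8.00: 76, 9; 12.0: 75, 8; 20.0: 65, 15; 25.0: 60, 22; 30.0: 55, 24
- maple (time / h: starting material / %, product / %): 2.50: 82, 11; 4.00: 73, 10; 6.00: 67, 24; 8.00: 56, 26; 12.0: 48, 35; 20.0: 34, 48; 30.0: 20, 59
- alder (time / h: starting material / %, product / %): 2.50: 78, 4; 8.00: 57, 13; 15.0: 44, 21; 20.0: 42, 25; 30.0: 27, 33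

(scatter of a reading: 1.5 percentage points)

- acid is the free proton; pH is minus the decimal logarithm of its molar concentration

1. part of the starting material that has reacted at 30 h
2. pH of the solution at 30 h

How much of the charge does the protic impurity take? In the flask its ratio to starting material is 20.0 %. At the last readings, the gap between starting material and product is 21.0 % in maple, and 40.0 % in alder against a ratio of 38.5 %. So we treat the impurity as a limiting reagent that removes its own share, leaving a free share of 80.0 % of the flask's charge.

How does acid act on that free share? Take starting material left at 30 h over the free share: the logarithms of this fraction in maple and larch stand 3.70 to one, and their acid charges 4.00 to one. We read that as pseudo-first-order decay, with acid as the constant.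

What survives in the flask? It holds half of maple's acid, so we take the square root of maple's fraction: 50.0 %, our survival fraction, the part of the free share that this acid leaves at 30 h. Squaring larch's fraction reads 47.3 %, but a square swells scatter where a root shrinks it, so we keep maple's. We reckon 60.0 % reacted, with the acid held at its charge.

The forecast reads “Acid stays catalytic, since the rate constant holds throughout the runs” and gives 60 % reacted and pH 3.585.

The flask gives 59.3 % reacted and pH 3.58.

    starting material + acid → weak acid + acid + product (k = 83.0 M⁻¹ h⁻¹)
    starting material + protic impurity → quenched substrate (k = 10.0 M⁻¹ h⁻¹)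
    starting material → weak acid + product (k = 7.40 × 10⁻⁵ h⁻¹)
    weak acid ⇌ conjugate base + acid, settled at all times (K = 5.00 × 10⁻¹⁰ M)

The flask holds 19.8 % quenched substrate, and its 40.7 % of starting material over the free share is 50.9 %, beside our 50.0 %. A neighbouring flask, charged with 65 mM of starting material at the same acid, impurity and time, has a free share of 92.0 %. The same survival fraction leaves it 46.0 %, so 54.0 % reacted. That neighbouring flask ends with 8.00 % quenched substrate, 0 % of its impurity and 47.9 % of its starting material, with 52.1 % reacted.

The runs were computed on assumed constants; noise was put on by code.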